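**Retrosynthetic overview**
1. Target 24 ⇐ ester 22: the last steps are acidolysis of a 4-methoxybenzyl ester, oxidation of the C-12 silyl ether to the enal, and 6-O-acylation of diol 16 with octatrienoic acid 20.
2. cis-6,9-Diol 16 ⇐ endoperoxide 15 ⇐ singlet-oxygen [4+2] on the cis-fused dienoate 14, on its convex face (sets C-6 and C-9 together).
3. Dienoate 14 ⇐ dienyl triflate 13 (Pd/CO carbonylation brings C-11) ⇐ enone 10 (Morita–Baylis–Hillman reaction brings C-12).
4. Ring A is closed second: 10 ⇐ dienone 8 by a hydrogen-atom-transfer radical 6-exo cyclisation; the tether on C-10 enforces the cis fusion (sets C-5).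
5. Ring B comes first, from 2-methylcyclohexane-1,3-dione: 8 ⇐ hydroxy ketone 5 ⇐ ketoreductase desymmetrisation of achiral dione 4 (sets C-10) ⇐ 1 + acrolein, then Wittig.

Assumption: positions are called by drimane numbering (C-5/C-10 ring fusion, C-6 acyloxy carbon, C-9 carbinol, C-11 carboxyl, C-12 formyl); the SMILES is read as the cis-fused (5R,6R,9R,10S) isomer with 10-CH3, 5-H, 6-O and 9-OH on one face, made in the open aldehyde–acid form drawn (it may equilibrate with its cyclic lactol).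

**Route**

Step 1
Reactants: 1 2-methylcyclohexane-1,3-dione; 2 acrolein
Product: 3 3-(1-methyl-2,6-dioxocyclohexyl)propanal
Conditions: H2O, rt
Reagents that add atoms: none
Why: Michael addition of the enolised dione to acrolein gives the 2,2-disubstituted dione, which is achiral.

Step 2
Reactants: 3 keto aldehyde
Product: 4 2-methyl-2-(4-methylpent-3-en-1-yl)cyclohexane-1,3-dione
Conditions: i-PrPPh3I, n-BuLi, THF, 0 °C; then 3, −78 °C to 0 °C
Reagents that add atoms: isopropyltriphenylphosphonium iodide, CC(C)[P+](c1ccccc1)(c1ccccc1)c1ccccc1.[I-]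
Why: Wittig olefination, in which the unstabilised ylide takes the aldehyde far faster than the two hindered ring ketones; the product is still achiral.

Step 3
Reactants: 4 prochiral dione
Product: 5 (2S,3S)-3-hydroxy-2-methyl-2-(4-methylpent-3-en-1-yl)cyclohexan-1-one
Conditions: ketoreductase (KRED), NADP+ (cat.), i-PrOH, phosphate buffer pH 7, DMSO (5%), 30 °C
Reagents that add atoms: none
Why: Enzymatic desymmetrising carbonyl reduction, in which the ketoreductase (an NADPH-dependent alcohol dehydrogenase) reduces one of the two enantiotopic carbonyls and so fixes the quaternary carbon (future C-10) as S and the carbinol as S, the sense typical of yeast-type reductases on 2-alkyl-2-methylcyclohexane-1,3-diones.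

Step 4
Reactants: 5 hydroxy ketone
Product: 6 (1S,2S)-2-methyl-2-(4-methylpent-3-en-1-yl)-3-oxocyclohexyl methanesulfonate
Conditions: MsCl, Et3N, CH2Cl2, 0 °C
Reagents that add atoms: methanesulfonyl chloride, CS(=O)(=O)Cl
Why: O-Sulfonylation turns the carbinol into a leaving group; there is no hydrogen between it and the ketone, so nothing eliminates yet.

Step 5
Reactants: 6 keto mesylate
Product: 7 (1S,6S)-6-methyl-6-(4-methylpent-3-en-1-yl)-5-oxocyclohex-3-en-1-yl methanesulfonate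
Conditions: IBX, 4-methoxypyridine N-oxide, DMSO, rt
Reagents that add atoms: none
Why: IBX dehydrogenation of the ketone to the enone can only go to the one enolisable side, because the other alpha carbon is quaternary.

Step 6
Reactants: 7 enone mesylate
Product: 8 (6S)-6-methyl-6-(4-methylpent-3-en-1-yl)cyclohexa-2,4-dien-1-one
Conditions: DBU, CH2Cl2, 0 °C to rt (used at once, kept cold and dark)
Reagents that add atoms: none
Why: Vinylogous E1cB elimination (gamma-deprotonation, loss of mesylate) gives the linear 2,4-dienone; the carbinol centre is erased and the quaternary centre is untouched.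

Step 7
Reactants: 8 dienone
Product: 10 (4aR,8aS)-5,5,8a-trimethyl-4a,5,6,7,8,8a-hexahydronaphthalen-1(4H)-one, via deconjugated enone 9 (not isolated)
Conditions: Fe(acac)3 (30 mol%), PhSiH3, EtOH/(CH2OH)2, 60 °C, high dilution; then DBU (cat.), CH2Cl2, rt
Reagents that add atoms: none
Why: Iron-hydride hydrogen-atom transfer to the trisubstituted alkene gives the tertiary C-4 radical, which adds 6-exo (Giese-type 1,6-addition) to C-5 of the planar dienone from the only face its tether on C-10 can reach, so 5-H ends syn to 10-CH3 (cis-decalin), and DBU then moves the double bond into conjugation.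

Step 8
Reactants: 10 cis-fused enone
Product: 11 (4aR,8aS)-2-(hydroxymethyl)-5,5,8a-trimethyl-4a,5,6,7,8,8a-hexahydronaphthalen-1(4H)-one
Conditions: aq. CH2O, DMAP (cat.), THF/H2O, rt
Reagents that add atoms: formaldehyde, C=O
Why: Morita–Baylis–Hillman hydroxymethylation places C-12 on the alpha carbon (C-8) of the enone, whose beta carbon is unhindered.

Step 9
Reactants: 11 allylic alcohol
Product: 12 (4aR,8aS)-5,5,8a-trimethyl-2-{[(triethylsilyl)oxy]methyl}-4a,5,6,7,8,8a-hexahydronaphthalen-1(4H)-one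
Conditions: Et3SiCl, imidazole, CH2Cl2, 0 °C
Reagents that add atoms: chlorotriethylsilane, CC[Si](CC)(CC)Cl
Why: Silylation protects the primary alcohol against the base of the next step and against lactonisation later.

Step 10
Reactants: 12 silyl ether enone
Product: 13 (4aR,8aS)-5,5,8a-trimethyl-2-{[(triethylsilyl)oxy]methyl}-4a,5,6,7,8,8a-hexahydronaphthalen-1-yl trifluoromethanesulfonate
Conditions: KN(SiMe3)2, THF, −78 °C; PhNTf2, −78 to 0 °C
Reagents that add atoms: N-phenylbis(trifluoromethanesulfonimide), O=S(=O)(N(c1ccccc1)S(=O)(=O)C(F)(F)F)C(F)(F)F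
Why: Enol triflate formation: with C-10 quaternary the only acidic position is gamma (C-6), so the through-conjugated dienolate forms and is O-triflated to the 6,8-diene.

Step 11
Reactants: 13 dienyl triflate
Product: 14 4-methoxybenzyl (4aR,8aS)-5,5,8a-trimethyl-2-{[(triethylsilyl)oxy]methyl}-4a,5,6,7,8,8a-hexahydronaphthalene-1-carboxylate
Conditions: CO (1 atm), 4-MeOC6H4CH2OH, Pd(OAc)2 (10 mol%), dppp, Et3N, DMF, 60 °C
Reagents that add atoms: carbon monoxide, [C-]#[O+]; 4-methoxybenzyl alcohol, COc1ccc(CO)cc1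
Why: Palladium-catalysed alkoxycarbonylation of the vinyl triflate (oxidative addition, CO insertion, alcoholysis) installs C-11 at the ester oxidation level.

Step 12
Reactants: 14 dienoate
Product: 15 4-methoxybenzyl (1R,4R,4aR,8aS)-5,5,8a-trimethyl-2-{[(triethylsilyl)oxy]methyl}-1,4,4a,5,6,7,8,8a-octahydro-1,4-epidioxynaphthalene-1-carboxylate
Conditions: O2, hν (visible), tetraphenylporphyrin (cat.), CH2Cl2, −20 °C
Reagents that add atoms: dioxygen, O=O
Why: [4+2] Cycloaddition of singlet oxygen to the s-cis diene takes place on the convex face of the cis-decalin (the face of 5-H and 10-CH3, since ring A and its gem-dimethyl group shield the other), which puts both the C-6 and C-9 oxygens syn to 10-CH3 and leaves C-11 on the opposite face.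

Step 13
Reactants: 15 endoperoxide
Product: 16 4-methoxybenzyl (1R,4R,4aR,8aS)-1,4-dihydroxy-5,5,8a-trimethyl-2-{[(triethylsilyl)oxy]methyl}-1,4,4a,5,6,7,8,8a-octahydronaphthalene-1-carboxylate
Conditions: thiourea, MeOH, rt
Reagents that add atoms: none
Why: Reductive cleavage of the O–O bond by thiourea gives the cis-1,4-diol with retention at both carbons under neutral conditions.

Step 14
Reactants: 17 (2E,4E)-hexa-2,4-dienal; 18 malonic acid
Product: 20 (2E,4E,6E)-octa-2,4,6-trienoic acid, via dienylidenemalonic acid 19 (not isolated)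
Conditions: pyridine, piperidine (cat.), 90 °C
Reagents that add atoms: none
Why: Knoevenagel–Doebner condensation followed by decarboxylation gives the all-E trienoic acid.

Step 15
Reactants: 16 diol; 20 trienoic acid
Product: 22 4-methoxybenzyl (1R,4R,4aR,8aS)-1-hydroxy-5,5,8a-trimethyl-4-{[(2E,4E,6E)-octa-2,4,6-trienoyl]oxy}-2-{[(triethylsilyl)oxy]methyl}-1,4,4a,5,6,7,8,8a-octahydronaphthalene-1-carboxylate, via mixed anhydride 21 (not isolated)
Conditions: 2,4,6-Cl3C6H2COCl, Et3N, toluene, rt; then 16, DMAP, rt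
Reagents that add atoms: none
Why: Yamaguchi esterification acylates the secondary allylic 6-OH only (the tertiary 9-OH is inert) and, being O-acylation, keeps the C-6 configuration.

Step 16
Reactants: 22 silyl ether
Product: 23 4-methoxybenzyl (1R,4R,4aR,8aS)-2-formyl-1-hydroxy-5,5,8a-trimethyl-4-{[(2E,4E,6E)-octa-2,4,6-trienoyl]oxy}-1,4,4a,5,6,7,8,8a-octahydronaphthalene-1-carboxylate
Conditions: (COCl)2, DMSO, CH2Cl2, −78 to −40 °C; then Et3N, −78 °C to rt
Reagents that add atoms: none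
Why: Swern-type oxidation in which the chlorosulfonium reagent exchanges the primary allylic triethylsilyl group directly, so the enal forms without a free gamma-hydroxy ester that could lactonise.

Step 17
Reactants: 23 aldehyde ester
Product: 24 (1R,4R,4aR,8aS)-2-formyl-1-hydroxy-5,5,8a-trimethyl-4-{[(2E,4E,6E)-octa-2,4,6-trienoyl]oxy}-1,4,4a,5,6,7,8,8a-octahydronaphthalene-1-carboxylic acid
Conditions: CF3CO2H, anisole, CH2Cl2, 0 °C
Reagents that add atoms: none
Why: Acidolysis (SN1-type) of the 4-methoxybenzyl ester, with the benzylic cation trapped by anisole, frees the acid without touching the trienoate, the enal or the tertiary alcohol.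

**Compound list**
1 | 2-methylcyclohexane-1,3-dione | CC1C(=O)CCCC1=O | starting material
2 | acrolein (prop-2-enal) | C=CC=O | starting material
3 | 3-(1-methyl-2,6-dioxocyclohexyl)propanal | CC1(CCC=O)C(=O)CCCC1=O | intermediate
4 | 2-methyl-2-(4-methylpent-3-en-1-yl)cyclohexane-1,3-dione | CC(C)=CCCC1(C)C(=O)CCCC1=O | intermediate
5 | (2S,3S)-3-hydroxy-2-methyl-2-(4-methylpent-3-en-1-yl)cyclohexan-1-one | O=C1CCC[C@H](O)[C@]1(C)CCC=C(C)C | intermediate
6 | (1S,2S)-2-methyl-2-(4-methylpent-3-en-1-yl)-3-oxocyclohexyl methanesulfonate | O=C1CCC[C@H](OS(C)(=O)=O)[C@]1(C)CCC=C(C)C | intermediate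
7 | (1S,6S)-6-methyl-6-(4-methylpent-3-en-1-yl)-5-oxocyclohex-3-en-1-yl methanesulfonate | O=C1C=CC[C@H](OS(C)(=O)=O)[C@]1(C)CCC=C(C)C | intermediate
8 | (6S)-6-methyl-6-(4-methylpent-3-en-1-yl)cyclohexa-2,4-dien-1-one | O=C1C=CC=C[C@]1(C)CCC=C(C)C | intermediate
9 | (4aR,8aS)-5,5,8a-trimethyl-4a,5,6,7,8,8a-hexahydronaphthalen-1(2H)-one | O=C1CC=C[C@@H]2C(C)(C)CCC[C@]12C | intermediate
10 | (4aR,8aS)-5,5,8a-trimethyl-4a,5,6,7,8,8a-hexahydronaphthalen-1(4H)-one | O=C1C=CC[C@@H]2C(C)(C)CCC[C@]12C | intermediate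
11 | (4aR,8aS)-2-(hydroxymethyl)-5,5,8a-trimethyl-4a,5,6,7,8,8a-hexahydronaphthalen-1(4H)-one | O=C1C(CO)=CC[C@@H]2C(C)(C)CCC[C@]12C | intermediate
12 | (4aR,8aS)-5,5,8a-trimethyl-2-{[(triethylsilyl)oxy]methyl}-4a,5,6,7,8,8a-hexahydronaphthalen-1(4H)-one | O=C1C(CO[Si](CC)(CC)CC)=CC[C@@H]2C(C)(C)CCC[C@]12C | intermediate
13 | (4aR,8aS)-5,5,8a-trimethyl-2-{[(triethylsilyl)oxy]methyl}-4a,5,6,7,8,8a-hexahydronaphthalen-1-yl trifluoromethanesulfonate | O=S(=O)(OC1=C(CO[Si](CC)(CC)CC)C=C[C@@H]2C(C)(C)CCC[C@]12C)C(F)(F)F | intermediate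
14 | 4-methoxybenzyl (4aR,8aS)-5,5,8a-trimethyl-2-{[(triethylsilyl)oxy]methyl}-4a,5,6,7,8,8a-hexahydronaphthalene-1-carboxylate | O=C(OCc1ccc(OC)cc1)C1=C(CO[Si](CC)(CC)CC)C=C[C@@H]2C(C)(C)CCC[C@]12C | intermediate
15 | 4-methoxybenzyl (1R,4R,4aR,8aS)-5,5,8a-trimethyl-2-{[(triethylsilyl)oxy]methyl}-1,4,4a,5,6,7,8,8a-octahydro-1,4-epidioxynaphthalene-1-carboxylate | O=C(OCc1ccc(OC)cc1)[C@]12OO[C@H](C=C1CO[Si](CC)(CC)CC)[C@@H]3C(C)(C)CCC[C@]23C | intermediate
16 | 4-methoxybenzyl (1R,4R,4aR,8aS)-1,4-dihydroxy-5,5,8a-trimethyl-2-{[(triethylsilyl)oxy]methyl}-1,4,4a,5,6,7,8,8a-octahydronaphthalene-1-carboxylate | O=C(OCc1ccc(OC)cc1)[C@]1(O)C(CO[Si](CC)(CC)CC)=C[C@@H](O)[C@@H]2C(C)(C)CCC[C@]12C | intermediate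
17 | (2E,4E)-hexa-2,4-dienal (sorbaldehyde) | C/C=C/C=C/C=O | starting material
18 | malonic acid | OC(=O)CC(=O)O | starting material
19 | 2-[(2E,4E)-hexa-2,4-dien-1-ylidene]propanedioic acid | C/C=C/C=C/C=C(C(=O)O)C(=O)O | intermediate
20 | (2E,4E,6E)-octa-2,4,6-trienoic acid | C/C=C/C=C/C=C/C(=O)O | intermediate
21 | (2E,4E,6E)-octa-2,4,6-trienoic 2,4,6-trichlorobenzoic anhydride | C/C=C/C=C/C=C/C(=O)OC(=O)c1c(Cl)cc(Cl)cc1Cl | intermediate
22 | 4-methoxybenzyl (1R,4R,4aR,8aS)-1-hydroxy-5,5,8a-trimethyl-4-{[(2E,4E,6E)-octa-2,4,6-trienoyl]oxy}-2-{[(triethylsilyl)oxy]methyl}-1,4,4a,5,6,7,8,8a-octahydronaphthalene-1-carboxylate | C/C=C/C=C/C=C/C(=O)O[C@@H]1C=C(CO[Si](CC)(CC)CC)[C@@](O)(C(=O)OCc2ccc(OC)cc2)[C@@]2(C)CCCC(C)(C)[C@@H]12 | intermediate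
23 | 4-methoxybenzyl (1R,4R,4aR,8aS)-2-formyl-1-hydroxy-5,5,8a-trimethyl-4-{[(2E,4E,6E)-octa-2,4,6-trienoyl]oxy}-1,4,4a,5,6,7,8,8a-octahydronaphthalene-1-carboxylate | C/C=C/C=C/C=C/C(=O)O[C@@H]1C=C(C=O)[C@@](O)(C(=O)OCc2ccc(OC)cc2)[C@@]2(C)CCCC(C)(C)[C@@H]12 | intermediate
24 | (1R,4R,4aR,8aS)-2-formyl-1-hydroxy-5,5,8a-trimethyl-4-{[(2E,4E,6E)-octa-2,4,6-trienoyl]oxy}-1,4,4a,5,6,7,8,8a-octahydronaphthalene-1-carboxylic acid | C/C=C/C=C/C=C/C(=O)O[C@@H]1C=C(C=O)[C@@](O)(C(=O)O)[C@@]2(C)CCCC(C)(C)[C@@H]12 | target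

**Step count**
Total: 17 steps. Longest linear sequence: 16 steps (steps 1–13 and 15–17; step 14 makes the side-chain acid).

**Three steps most likely to fail, each with a fallback**

The radical ring closure (step 7). The iron hydride may reduce the electrophilic dienone 8 instead of the side-chain alkene, and 8 can dimerise on warming. The fallback sets out from 8 and generates the same tertiary radical without a metal hydride. mCPBA epoxidises only the electron-rich side-chain alkene to (6S)-6-[2-(3,3-dimethyloxiran-2-yl)ethyl]-6-methylcyclohexa-2,4-dien-1-one F3. Cp2TiCl (from Cp2TiCl2 and Zn, THF) opens the epoxide homolytically; 6-exo closure on C-5 and DBU treatment give (4aR,8aS)-6-hydroxy-5,5,8a-trimethyl-4a,5,6,7,8,8a-hexahydronaphthalen-1(4H)-one F4 with the same cis fusion. The extra hydroxyl is removed by Barton–McCombie deoxygenation through O-[(4aS,8aR)-1,1,4a-trimethyl-5-oxo-1,2,3,4,4a,5,8,8a-octahydronaphthalen-2-yl] 1H-imidazole-1-carbothioate F5 (1,1'-thiocarbonyldiimidazole, then Bu3SnH, AIBN, toluene, 80 °C). The route is rejoined at 10.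

The photooxygenation (step 12). The ester on the diene terminus makes 14 a slow partner for electrophilic singlet oxygen, so ene products or decomposition may win. The fallback sets out from 14 and carries C-11 through the cycloaddition at the alcohol oxidation level.
- i-Bu2AlH reduces the ester to the dienyl carbinol [(4aR,8aS)-5,5,8a-trimethyl-2-{[(triethylsilyl)oxy]methyl}-4a,5,6,7,8,8a-hexahydronaphthalen-1-yl]methanol F6, and allyl chloroformate/pyridine gives its allyl carbonate F7.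
- The now electron-rich diene is photooxygenated as before to endoperoxide F8 and reduced with thiourea to cis-diol F9.
- Yamaguchi acylation with 20 gives the 6-O-octatrienoate F10, and Pd(PPh3)4/PhSiH3 removes the allyl carbonate to give the C-11 alcohol F11.
- Dess–Martin periodinane gives the C-11 aldehyde F12, and NaClO2/NaH2PO4/2-methylbut-2-ene gives the C-11 acid F13.
- 4-Methoxybenzyl chloride and Cs2CO3 in DMF esterify F13, and the route is rejoined at 22.

The olefination next to the 1,3-dione (step 2). The basic ylide can enolise aldehyde 3 or trigger its intramolecular aldol reaction. The fallback sets out from 1 and introduces the side chain by alkylation instead. Condensation with N,N-dimethylhydrazine gives the vinylogous hydrazide 3-(2,2-dimethylhydrazinyl)-2-methylcyclohex-2-en-1-one F1. Its potassium salt (KH, THF) is C-alkylated by 5-iodo-2-methylpent-2-ene to 3-(2,2-dimethylhydrazinylidene)-2-methyl-2-(4-methylpent-3-en-1-yl)cyclohexan-1-one F2 (racemic; this centre disappears again on hydrolysis). Cu(OAc)2 in aqueous THF hydrolyses the hydrazone, and the route is rejoined at achiral dione 4.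

**Further compounds**
F1 | step 2 | 3-(2,2-dimethylhydrazinyl)-2-methylcyclohex-2-en-1-one | CC1=C(NN(C)C)CCCC1=O
F2 | step 2 | 3-(2,2-dimethylhydrazinylidene)-2-methyl-2-(4-methylpent-3-en-1-yl)cyclohexan-1-one (racemic) | CC(C)=CCCC1(C)C(=O)CCCC1=NN(C)C
F3 | step 7 | (6S)-6-[2-(3,3-dimethyloxiran-2-yl)ethyl]-6-methylcyclohexa-2,4-dien-1-one (both epoxide epimers) | O=C1C=CC=C[C@]1(C)CCC1OC1(C)C
F4 | step 7 | (4aR,8aS)-6-hydroxy-5,5,8a-trimethyl-4a,5,6,7,8,8a-hexahydronaphthalen-1(4H)-one (C-6 epimers) | O=C1C=CC[C@@H]2C(C)(C)C(O)CC[C@]12C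
F5 | step 7 | O-[(4aS,8aR)-1,1,4a-trimethyl-5-oxo-1,2,3,4,4a,5,8,8a-octahydronaphthalen-2-yl] 1H-imidazole-1-carbothioate (C-2 epimers) | O=C1C=CC[C@@H]2C(C)(C)C(OC(=S)n3ccnc3)CC[C@]12C
F6 | step 12 | [(4aR,8aS)-5,5,8a-trimethyl-2-{[(triethylsilyl)oxy]methyl}-4a,5,6,7,8,8a-hexahydronaphthalen-1-yl]methanol | OCC1=C(CO[Si](CC)(CC)CC)C=C[C@@H]2C(C)(C)CCC[C@]12C
F7 | step 12 | [(4aR,8aS)-5,5,8a-trimethyl-2-{[(triethylsilyl)oxy]methyl}-4a,5,6,7,8,8a-hexahydronaphthalen-1-yl]methyl prop-2-en-1-yl carbonate | C=CCOC(=O)OCC1=C(CO[Si](CC)(CC)CC)C=C[C@@H]2C(C)(C)CCC[C@]12C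
F8 | step 12 | [(1R,4R,4aR,8aS)-5,5,8a-trimethyl-2-{[(triethylsilyl)oxy]methyl}-1,4,4a,5,6,7,8,8a-octahydro-1,4-epidioxynaphthalen-1-yl]methyl prop-2-en-1-yl carbonate | C=CCOC(=O)OC[C@]12OO[C@H](C=C1CO[Si](CC)(CC)CC)[C@@H]3C(C)(C)CCC[C@]23C
F9 | step 12 | [(1R,4R,4aR,8aS)-1,4-dihydroxy-5,5,8a-trimethyl-2-{[(triethylsilyl)oxy]methyl}-1,4,4a,5,6,7,8,8a-octahydronaphthalen-1-yl]methyl prop-2-en-1-yl carbonate | C=CCOC(=O)OC[C@]1(O)C(CO[Si](CC)(CC)CC)=C[C@@H](O)[C@@H]2C(C)(C)CCC[C@]12C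
F10 | step 12 | (1R,4R,4aS,8aR)-4-hydroxy-4a,8,8-trimethyl-4-({[(prop-2-en-1-yloxy)carbonyl]oxy}methyl)-3-{[(triethylsilyl)oxy]methyl}-1,4,4a,5,6,7,8,8a-octahydronaphthalen-1-yl (2E,4E,6E)-octa-2,4,6-trienoate | C/C=C/C=C/C=C/C(=O)O[C@@H]1C=C(CO[Si](CC)(CC)CC)[C@@](O)(COC(=O)OCC=C)[C@@]2(C)CCCC(C)(C)[C@@H]12
F11 | step 12 | (1R,4R,4aS,8aR)-4-hydroxy-4-(hydroxymethyl)-4a,8,8-trimethyl-3-{[(triethylsilyl)oxy]methyl}-1,4,4a,5,6,7,8,8a-octahydronaphthalen-1-yl (2E,4E,6E)-octa-2,4,6-trienoate | C/C=C/C=C/C=C/C(=O)O[C@@H]1C=C(CO[Si](CC)(CC)CC)[C@@](O)(CO)[C@@]2(C)CCCC(C)(C)[C@@H]12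
F12 | step 12 | (1R,4R,4aS,8aR)-4-formyl-4-hydroxy-4a,8,8-trimethyl-3-{[(triethylsilyl)oxy]methyl}-1,4,4a,5,6,7,8,8a-octahydronaphthalen-1-yl (2E,4E,6E)-octa-2,4,6-trienoate | C/C=C/C=C/C=C/C(=O)O[C@@H]1C=C(CO[Si](CC)(CC)CC)[C@@](O)(C=O)[C@@]2(C)CCCC(C)(C)[C@@H]12
F13 | step 12 | (1R,4R,4aR,8aS)-1-hydroxy-5,5,8a-trimethyl-4-{[(2E,4E,6E)-octa-2,4,6-trienoyl]oxy}-2-{[(triethylsilyl)oxy]methyl}-1,4,4a,5,6,7,8,8a-octahydronaphthalene-1-carboxylic acid | C/C=C/C=C/C=C/C(=O)O[C@@H]1C=C(CO[Si](CC)(CC)CC)[C@@](O)(C(=O)O)[C@@]2(C)CCCC(C)(C)[C@@H]12
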